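We have no constants for this flask, so we read one off the earlier runs.

common to all: starting material 0.10 M

| charge | enzyme | remark | time |
|---|---|---|---|
| winter | 0.0097 mol% | run made earlier |  |
| autumn | 0.019 mol% | run made earlier |  |
| dusk | 0.037 mol% | run made earlier |  |
| alpha | 0.01 mol% |  | 20 h |
| zeta | 0.04 mol% |  | 6.0 h |

- winter (time / h: target / %, starting material / %): 2.00: 54, 42; 4.00: 67, 27; 6.00: 75, 18; 8.00: 79, 14; 10.0: 84, 9
- autumn (time / h: target / %, starting material / %): 2.00: 67, 26; 4.00: 82, 13; 6.00: 88, 10; 8.00: 93, 5; 10.0: 92, 2
- dusk (time / h: target / %, starting material / %): 0.833: 67, 34; 2.50: 84, 14; 5.00: 93, 2; 8.00: 98, 2; 10.0: 97, 0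

(standard deviation of a reading: 1.5 percentage points)



- the flask that ends with the higher amount of target, in percent of the starting material charged, or "neither" when 2 percentage points or less lies between them (alpha / zeta / neither)
- final target, as a percentage of the starting material charged, in alpha
- final target, as a percentage of the starting material charged, in zeta

At the last reading of each run, target and starting material together add up to less than the charge. Suppose the enzyme and an unseen leak both draw on the starting material in proportion to what stands there. The ratio of their rates then contains no time, and the part missing per part of target equals a fixed loading divided by the enzyme loading. The last readings give 0.0833 at 0.0097 mol%, 0.0652 at 0.019 mol% and 0.0309 at 0.037 mol%, all rough given the scatter. Their products with the loading average 0.0011 mol%. This is the break-even loading, the enzyme loading at which leak and enzyme draw equally; loading over it is a selectivity factor.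

So target is the starting material consumed divided by one plus break-even over loading. Two extremes follow: with that ratio at zero, target equals what was consumed, and with the ratio very large, target tends to nothing. Our flasks lie near the first extreme, with ratios 0.106 for alpha and 0.0266 for zeta.

For what remains we compare loading times time. Alpha's product is 1.05 times that of the autumn run's last reading, which showed 2% of starting material. Zeta's product is 1.30 times that of the dusk run at 5.00 h, so more than that reading's, which showed 2% of starting material. We reckon 88.6% for alpha and 95.5% for zeta, a gap above the margin.

The forecast, close to this by its own route, says zeta, with 88% for alpha and 95% for zeta, on this ground: “Slower runs lose more, which fits an uncatalysed side loss of starting material”.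

The simulation gives zeta, with 95.9% against 90.9% for alpha.

    starting material + enzyme → target + enzyme, rate k1*[starting material]*[enzyme]/(1 + ([starting material]/Km1) + ([target]/Kp1)) (0.0664 M, 0.543 mM, k = 2.37 × 10⁶ L mol⁻¹ h⁻¹)
    starting material ⇌ dormant form (K = 0.900, k = 0.0335 h⁻¹)
    target → over-reaction product (k = 4.49 × 10⁻⁵ h⁻¹)

The leak is the dormant form. At the end of zeta, dormant form per target is 0.0268 against 0.0266 reckoned. In alpha it is 0.0700 against 0.106, the dormant form falling from 7.31% at 10.0 h to 6.36% at 20.0 h. For the neighbour of alpha charged with 0.025 mol% of enzyme, the break-even loading 0.0011 mol% gives a ratio of 0.0426 and target 95.6%. That flask ends with dormant form per target 0.0272 and target 97.0%.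

The data are calculated with constants of no real substance; the scatter is artificial.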